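Follow one molecule of solid substrate.

all flasks: solid substrate 10 mM
- dawn: reagent 6.7 mM; protic impurity 0.50 mM; run made earlier
- dusk: reagent 15 mM; protic impurity 0.50 mM; run made earlier
- flask: reagent 10.0 mM; protic impurity 0.500 mM; time 5.0 h

| run | time / h | target / % | side product / % | solid substrate / % |
|---|---|---|---|---|
| dawn | 0.667 | 22 | 66 | 0 |
| dawn | 1.33 | 25 | 67 | 0 |
| dawn | 2.00 | 23 | 71 | 0 |
| dawn | 2.50 | 22 | 70 | 1 |
| dawn | 3.00 | 20 | 72 | 0 |
| dawn | 4.00 | 27 | 73 | 1 |
| dusk | 0.250 | 57 | 35 | 0 |
| dusk | 0.833 | 61 | 36 | 1 |
| dusk | 1.33 | 58 | 37 | 0 |
| dusk | 2.00 | 56 | 33 | 0 |
| dusk | 3.00 | 59 | 31 | 0 |
| dusk | 4.00 | 55 | 36 | 0 |

(standard deviation of a reading: 2 percentage points)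

* which holds at 5.0 h: what has brought the reaction to rest, or that it has not come to rest (for what has run out or reacted, a solid counts together with what of it has only dissolved) (all of the solid substrate has reacted / the reagent has run out first / it is still moving / forward and back rates have come level)
* the target standing at 5.0 h, as a percentage of the solid substrate charged
* the side product standing at 5.0 h, as a percentage of the solid substrate charged

- a species is counted by the solid substrate in it: one side product counts as two
- given per volume of solution although it is solid: solid substrate
- the numbers in the tables scatter with a standard deviation of 2 percentage points
- at the start none of the solid substrate is in solution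
- what has only dissolved of solid substrate counts as not reacted
- the reaction counts as stopped when no species that holds the solid substrate changes by six tenths of a point or more over the second half of the time

The ladder of times was short. On its fastest rung the solid substrate was consumed: the dusk run read 0% at 0.250 h, with the target already at its later level. On the next rung the dusk readings only scattered up to 4.00 h. Since 5.0 h is far longer than that first reading, I expected this flask to be at rest and its yields to be set by the chances at two forks, not by the clock.

At the first fork I let each protic impurity take one substrate, leaving S = 9.50 mM to react. At the second I read the chemistry as the forecast did: substrate meets reagent and gives target, or meets target and gives side product. With P the target and Q the side product, the chance f of meeting reagent is (P + Q/2)/(P + Q), a fraction of the encounters at this fork. The dawn averages, 23.2% and 69.8%, gave 0.625. The dusk averages, 57.7% and 34.7%, gave a higher 0.812.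

Taking r as reagent per S, dawn has 0.705, dusk 1.58 and this flask 1.05. I assumed the chance runs straight in ln r, which gave the fork chance f for this flask, 0.718. Counting molecules, my reckoning was target 41.4%, side product 53.6% and 31.8% of the reagent left, so the solid substrate is the limiting reagent.

The forecast, holding that “the reaction stops when the substrate is gone”, said all of the solid substrate has reacted, with target 43% (37% to 48%) and side product 50% (44% to 56%). My target was lower and my side product higher.

    solid substrate ⇌ dissolved substrate, rate k1*(cs1 - [dissolved substrate]) while solid is left; crystals form when [dissolved substrate] > cs1 (solubility = 7.70 mM, k = 0.00368 /s)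
    dissolved substrate + reagent → target (k = 0.407 /M/s)
    dissolved substrate + target → side product (k = 0.274 /M/s)
    solid substrate + protic impurity → quenched substrate (k = 7.27 /M/s)

The flask gave all of the solid substrate has reacted, with target 44.3% and side product 50.7%, as the forecast said. With the other amounts held, the side product has moved by 5 points at 8.96 mM or 11.3 mM of reagent, and the forecast's range ends about there. The result puts f at 0.733, above my reckoning.

In a second flask, the same but with 6.0 mM of solid substrate, r rises to 1.82, past dusk, and the line extended gives f = 0.845, so target 63.3% and side product 28.4%. Computed, that flask gave 61.4% and 30.4%.

The readings are simulated on assumed constants.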